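A reagent charge as large as the substrate charge waits in the second phase and has to cross into the reaction phase before it meets substrate.

    reagent in the reaction phase ⇌ reagent in the second phase, rate k1*([reagent in the reaction phase] - [reagent in the second phase]/K1) per volume of the first phase (K1 = 1.16, k1 = 0.240 s⁻¹)
    substrate + reagent in the reaction phase → target (k2 = 3.22 M⁻¹ s⁻¹)
    target ⇌ product in the second phase, rate k3*([target] - [product in the second phase]/K3) per volume of the first phase (K3 = 2.00, k3 = 0.0516 s⁻¹)
    target → decomposed product (k4 = 0.0258 s⁻¹)
    reagent in the reaction phase + target → over-reaction product (k5 = 6.13 M⁻¹ s⁻¹)
    reagent in the reaction phase ⇌ dormant form (K6 = 0.40, k6 = 0.0403 s⁻¹)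

substrate 24 mM; reagent in the second phase 24.0 mM; time 8.0 s; volume of the second phase over the first 0.50

- what is said of target includes product in the second phase
- in the second phase: reagent in the second phase, product in the second phase; everything else is in the first
- charges count per volume of the first phase; a concentration in a rate is the amount of a species over the volume of its own phase; every rate counts per litre of the first phase
- run time (flask): 8.0 s

* target and product in the second phase together at 8.0 s, in percent of the substrate charged
* the change that raises the amount of target and product in the second phase together at 8.0 s, in percent of the substrate charged most ("none" if none brings more than 2 percentage points) (Monday's / Friday's / Sunday's / none)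
* amount of target and product in the second phase together at 8.0 s, in percent of the substrate charged, after Sunday's

- Monday's: doubling the transfer coefficient of step 1, all else as stated
- Friday's: doubling the transfer coefficient of step 3, all else as stated
- Sunday's: doubling the amount of reagent in the second phase, all else as stated

**Bench rule.** Take the crossing as balanced. With partition ratio K and volume ratio v, divide the charge by one plus K·v to get the free reagent F = 15.2 mM. Hold F steady: substrate then decays pseudo-first-order at k·F, with k the rate constant of its reaction with reagent. That uses 32.4 % of the substrate in 8.0 s.

**Its border.** The rule needs the run to be long against the crossing and short against the drain on the reagent. The crossing relaxes with time constant τ = 1.53 s, shorter than the run. The drain, with c the substrate charge and d the rate constant towards the dormant form, is λ = (k·c + d) divided by one plus K·v, or 0.0744 s⁻¹. Here λ·t is 0.595, which is not small, so the rule reads too high.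

**My reckoning.** Let free reagent follow F(exp(−λt) − exp(−t/τ)), and average this over the run: the mean free reagent M is 8.56 mM. Substrate used is then 19.8 %. Target made evenly through the run is lost at the decomposition constant plus the over-reaction constant times M, which is 0.0783 s⁻¹. So I commit to y = 14.7 %. Sunday's doubles the reagent charge, which doubles M and gives 22.1 %. Monday's doubles the transfer coefficient of the reagent crossing, which halves τ, lifts M to 9.99 mM and gives 16.3 %. Friday's doubles the transfer coefficient of the target crossing and leaves M as it is in this reckoning. Choose Sunday's.

**The forecast.** It gives y = 16.2 %, above my figure, names Sunday's and puts that change at 24.1 %: “Supply of reagent limits the yield more than anything else”.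

**The result.** The simulation gives 16.1 % and 23.6 % after Sunday's, whose gain of 7.4 percentage points exceeds Monday's 1.2 points and Friday's 0.41 points. In this flask 21.5 % of the substrate was used, against 19.8 % from M. Now read the same charges at 5.0 s: M becomes 8.21 mM, substrate used 12.4 % and y 10.3 %. That neighbouring flask used 13.4 % of its substrate and held 11.3 %.

Its constants belong to no real substance; the flask was simulated.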